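Ring E is disconnected last. Its methylhydroquinone carries a free OH on the carbon next to the fusion atom bonded to Bq (aryl-bearing oxygen bridgehead) and the side-chain ether, ortho to CH3, next to the fusion atom bonded to Bh (CH–O bridgehead): a 4-alkoxyphenol, the pattern that an alkenyl alkoxycarbene, propyne and CO give. One Dötz benzannulation forms three ring E bonds, aromatises the ring and delivers the two para oxygens already differentiated. Its precursor is the complete 7-oxanorbornene, exo-fused to ring C and the chromone, with ring F on Bq and a pentacarbonylchromium 2-(trimethylsilyl)ethoxycarbene on the alkene carbon beside Bq.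

Key step: step 21

Remark (labels): the bicycle is numbered as a 7-oxanorbornene: C1 = Bq (bears ring F), C2 and C3 = alkene carbons next to Bq and Bh, C4 = Bh, C5 and C6 = sp3 carbons next to Bh and Bq, O7 = oxygen bridge. Chromone atoms keep their usual numbers (O1, C2, C3, C4=O, 5-OH, 7-CH2O); ring A is the chromone benzo ring.

Remark (assumption): compounds 15–26 are racemic and are drawn as the enantiomer carried on; which fraction of step 15 is 27 is settled by anomalous-dispersion X-ray analysis using the bromine atom.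

Remark (chemistry): any carbonyl on C5 or C6 with an α-hydrogen can lose the oxygen bridge by β-elimination once enolised, so steps 9–16 avoid free amide bases and strongly basic enolisation.

Step 1
Reactants: 1 resorcinol
Product: 2 1,3-bis(methoxymethoxy)benzene
Conditions: MeOCH2Cl (2.4 equiv), i-Pr2NEt, CH2Cl2, 0 °C → rt
Reagents that add atoms: chloromethyl methyl ether, COCCl
Why: Base-mediated O-alkylation of both phenols (Williamson-type etherification) installs the two acetal groups that direct the metalation of step 2.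

Step 2
Reactants: 2 1,3-bis(methoxymethoxy)benzene; 3 2,3-dibromofuran
Product: 6 3-bromo-2-[2,6-bis(methoxymethoxy)phenyl]furan, via aryllithium 4 (not isolated), via arylzinc chloride 5 (not isolated)
Conditions: n-BuLi, THF, 0 °C; ZnCl2, 0 °C → rt; 3, Pd(PPh3)4 (5 mol %), 50 °C
Reagents that add atoms: none
Why: Directed ortho-metalation between the two acetal oxygens, transmetalation to zinc and Negishi coupling at the more reactive C2–Br bond of the dibromofuran (next to the ring oxygen) should give the 2-aryl-3-bromofuran, the remaining bromide being the latent carboxyl position.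

Step 3
Reactants: 6 3-bromo-2-[2,6-bis(methoxymethoxy)phenyl]furan
Product: 7 2-(3-bromofuran-2-yl)benzene-1,3-diol
Conditions: HCl (1.25 M in MeOH), 40 °C
Reagents that add atoms: none
Why: Acid-catalysed transacetalisation to methanol removes both methoxymethyl groups and frees the phenols, one of which later captures the C6 carbonyl.

Step 4
Reactants: 8 3,5-dihydroxybenzyl alcohol
Product: 9 [3,5-bis(methoxymethoxy)phenyl]methanol
Conditions: MeOCH2Cl (2.2 equiv), K2CO3, acetone, 0 °C → rt
Reagents that add atoms: chloromethyl methyl ether, COCCl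
Why: Williamson etherification under carbonate base alkylates only the two phenoxides and leaves the benzylic alcohol free.

Step 5
Reactants: 9 [3,5-bis(methoxymethoxy)phenyl]methanol
Product: 10 {[3,5-bis(methoxymethoxy)phenyl]methoxy}tri(propan-2-yl)silane
Conditions: i-Pr3SiCl, imidazole, CH2Cl2, rt
Reagents that add atoms: chlorotri(propan-2-yl)silane, CC(C)[Si](Cl)(C(C)C)C(C)C
Why: Silylation of the primary alcohol gives a bulky silyl ether that should survive butyllithium, enolates and dilute acid and fall to fluoride in step 24.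

Step 6
Reactants: 10 {[3,5-bis(methoxymethoxy)phenyl]methoxy}tri(propan-2-yl)silane
Product: 12 1-[2,6-bis(methoxymethoxy)-4-({[tri(propan-2-yl)silyl]oxy}methyl)phenyl]ethan-1-one, via aryllithium 11 (not isolated)
Conditions: n-BuLi, THF, 0 °C; MeC(O)N(OMe)Me, −78 → 0 °C; aq. NH4Cl
Reagents that add atoms: N-methoxy-N-methylacetamide, CC(=O)N(C)OC
Why: Directed ortho-metalation at the carbon flanked by both acetal oxygens, then acylation by the N-methoxy-N-methylamide, whose chelated tetrahedral adduct prevents double addition, should give the methyl ketone.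

Step 7
Reactants: 12 1-[2,6-bis(methoxymethoxy)-4-({[tri(propan-2-yl)silyl]oxy}methyl)phenyl]ethan-1-one
Product: 13 1-[2,6-dihydroxy-4-({[tri(propan-2-yl)silyl]oxy}methyl)phenyl]ethan-1-one
Conditions: ZnBr2, n-PrSH, CH2Cl2, 0 °C
Reagents that add atoms: none
Why: Lewis acid and thiol cleave the two methoxymethyl ethers (acetal cleavage assisted by chelation to the ortho carbonyl) while the silyl ether is spared.

Step 8
Reactants: 7 2-(3-bromofuran-2-yl)benzene-1,3-diol; 14 maleic anhydride
Product: 16 racemic lactone acid, via exo anhydride cycloadduct 15 (not isolated)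
Conditions: 14 (1.1 equiv), MeCN (1 M), rt, 24 h; Et3N (1.2 equiv), 0 °C → rt; 1 M HCl
Reagents that add atoms: none
Why: Diels–Alder addition of maleic anhydride to the furan equilibrates to the exo adduct, in which the ring F phenol on Bq opens the anhydride at the neighbouring C6 carbonyl (six-membered aryl lactone, reachable only from the exo adduct); this locks the adduct, keeps the exo,cis arrangement at C5/C6 set by the suprafacial cycloaddition and tells the two carboxyl carbons apart.

Step 9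
Reactants: 16 racemic lactone acid
Product: 17 racemic lactol acid
Conditions: i-Bu2AlH (3.3 equiv), CH2Cl2–THF, −78 °C; aq. KNaC4H4O6
Reagents that add atoms: none
Why: Partial reduction of the aryl lactone to the lactol (aluminium hemiacetal stable at −78 °C) brings the C6 carbon to the aldehyde level, while the carboxylate formed in the flask is not reduced at this temperature.

Step 10
Reactants: 17 racemic lactol acid
Product: 19 racemic acyl chloride silyl acetal, via tris(silyl) derivative 18 (not isolated)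
Conditions: t-BuMe2SiOTf (3.3 equiv), 2,6-lutidine, CH2Cl2, −78 → 0 °C; evaporate; (COCl)2, DMF (cat.), CH2Cl2, 0 °C → rt
Reagents that add atoms: tert-butyldimethylsilyl trifluoromethanesulfonate, CC(C)(C)[Si](C)(C)OS(=O)(=O)C(F)(F)F; oxalyl chloride, O=C(Cl)C(Cl)=O
Why: Silylation masks the lactol as a base-stable silyl acetal and the free ring F phenol as a silyl ether, and the silyl ester formed alongside is turned into the acyl chloride by the chloroiminium reagent under neutral conditions.

Step 11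
Reactants: 19 racemic acyl chloride silyl acetal; 13 1-[2,6-dihydroxy-4-({[tri(propan-2-yl)silyl]oxy}methyl)phenyl]ethan-1-one
Product: 21 racemic β-diketone silyl acetal, via trilithium enolate 20 (not isolated)
Conditions: 13 (2.2 equiv), LiN(SiMe3)2 (6.6 equiv), THF, −78 → −20 °C; 19, −78 °C; AcOH, −78 °C → rt
Reagents that add atoms: none
Why: Crossed Claisen-type C-acylation of the preformed lithium polyanion of the o-hydroxyacetophenone by the acyl chloride at −78 °C forms the bond between chromone C3 and the future carbinol carbon; no amide base is left over (the second enolate equivalent only deprotonates the product), so C5–H should stay in place.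

Step 12
Reactants: 21 racemic β-diketone silyl acetal
Product: 24 racemic chromanone, via lactol diketone 22 (not isolated), via aroylcyclopentenone 23 (not isolated)
Conditions: AcOH–THF–H2O (3:1:1), rt; then piperidine (10 mol %), AcOH (20 mol %), PhMe, 0 °C → rt
Reagents that add atoms: none
Why: Mild acid hydrolysis of the silyl acetal frees the lactol, whose aldehyde form undergoes intramolecular Knoevenagel condensation with the β-diketone carbon (closing ring C, possible only for the exo,cis aldehyde), and the ring A phenol then adds to the new enone carbon (6-endo oxa-Michael) to give the chromanone, whose two new sp3 centres are uncontrolled and are erased in step 13.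

Step 13
Reactants: 24 racemic chromanone
Product: 25 racemic chromone ketone diol
Conditions: DDQ (1.1 equiv), 1,4-dioxane, rt; then Et3N (cat.)
Reagents that add atoms: none
Why: Dehydrogenation by DDQ (hydride abstraction at chromanone C2 of the enolised β-diketone) gives the γ-pyrone, and the trace of base should let any material in which the ring F phenol had added to the same carbon exchange by addition–elimination to the same, more stable chromone.

Step 14
Reactants: 25 racemic chromone ketone diol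
Product: 26 racemic tris(silyl) bromo ketone
Conditions: t-BuMe2SiOTf (2.4 equiv), 2,6-lutidine, CH2Cl2, −78 → 0 °C
Reagents that add atoms: tert-butyldimethylsilyl trifluoromethanesulfonate, CC(C)(C)[Si](C)(C)OS(=O)(=O)C(F)(F)F
Why: Silyl triflate with a hindered pyridine base silylates the remaining ring F phenol and the hydrogen-bonded chromone 5-OH at low temperature without enolising the ring C ketone.

Step 15
Reactants: 26 racemic tris(silyl) bromo ketone
Product: 27 (1R,4R,5R,6R) bromo ketone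
Conditions: preparative SFC, amylose tris(3,5-dimethylphenylcarbamate) stationary phase, CO2/i-PrOH
Reagents that add atoms: none
Why: Chromatographic resolution on a chiral stationary phase separates the enantiomers of a configurationally stable, lipophilic intermediate, so that the absolute configuration of Bq, Bh, C5 and C6 is fixed here.

Step 16
Reactants: 27 (1R,4R,5R,6R) bromo ketone
Product: 28 methoxyvinyl carbinol
Conditions: CH2=CHOMe, t-BuLi, THF, −78 → 0 °C; CeCl3, −78 °C; 27, −78 °C; aq. NH4Cl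
Reagents that add atoms: (1-methoxyvinyl)lithium, [Li]C(=C)OC (made in the flask from methyl vinyl ether, C=COC)
Why: 1,2-Addition of the weakly basic 1-methoxyvinyl cerium reagent (a methoxycarbonyl anion equivalent) to the ring C ketone, which is less hindered and more electrophilic than the chromone carbonyl, should occur on the ring C face turned away from the oxabicycle (syn to the C5/C6 hydrogens), so the new carbinol carbon gets its OH on the bridge side as in the target.

Step 17
Reactants: 28 methoxyvinyl carbinol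
Product: 29 hydroxy ester bromide
Conditions: O3, CH2Cl2–MeOH, −78 °C (Sudan Red 7B as end-point indicator); Me2S
Reagents that add atoms: ozone, [O-][O+]=O
Why: Ozonolysis cleaves the enol ether, by far the most electron-rich alkene present, and turns C(OMe)=CH2 directly into the methyl ester without touching the carbinol stereocentre.

Step 18
Reactants: 29 hydroxy ester bromide
Product: 30 carboxylic acid
Conditions: Pd(OAc)2 (10 mol %), Xantphos (12 mol %), CO (1 atm), Et3N, H2O, 1,4-dioxane, 60 °C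
Reagents that add atoms: carbon monoxide, [C-]#[O+]; water, O
Why: Palladium-catalysed hydroxycarbonylation (oxidative addition of zerovalent palladium into the alkenyl C–Br bond, CO insertion, hydrolysis of the acyl palladium) converts the bromide on C2 into the carboxylic acid.

Step 19
Reactants: 30 carboxylic acid
Product: 32 acyl chloride, via bis(triethylsilyl) derivative 31 (not isolated)
Conditions: Et3SiOTf (2.3 equiv), 2,6-lutidine, CH2Cl2, −78 → 0 °C; evaporate; (COCl)2, DMF (cat.), CH2Cl2, 0 °C → rt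
Reagents that add atoms: triethylsilyl trifluoromethanesulfonate, CC[Si](CC)(CC)OS(=O)(=O)C(F)(F)F; oxalyl chloride, O=C(Cl)C(Cl)=O
Why: The tertiary alcohol is protected as a triethylsilyl ether while the acid becomes a silyl ester, which the chloroiminium reagent turns into the acyl chloride without generating HCl.

Step 20
Reactants: 32 acyl chloride
Product: 36 carbene complex, via sodium acylchromate 33 (not isolated), via tetramethylammonium acylchromate 34 (not isolated), via acetoxycarbene complex 35 (not isolated)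
Conditions: Na2Cr(CO)5 [from Cr(CO)6 and NaC10H8, THF, −78 °C], THF, −78 → 0 °C; Me4NBr, H2O–CH2Cl2; AcBr, CH2Cl2, −40 °C; Me3SiCH2CH2OH, −40 → 0 °C
Reagents that add atoms: disodium pentacarbonylchromate, [Na+].[Na+].[Cr-2].[C-]#[O+].[C-]#[O+].[C-]#[O+].[C-]#[O+].[C-]#[O+]; 2-(trimethylsilyl)ethanol, OCC[Si](C)(C)C
Why: Acyl substitution of the chloride by the pentacarbonylchromate dianion gives the acylchromate, and since a 2-(trimethylsilyl)ethyl electrophile would fragment instead of alkylating, the alkoxy group is brought in by O-acylation with acetyl bromide and alcoholysis of the acyloxycarbene (addition–elimination at the carbene carbon).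

Step 21
Reactants: 36 carbene complex; 37 propyne
Product: 39 ring E phenol, via tricarbonylchromium arene complex 38 (not isolated)
Conditions: 37 (5 equiv), THF (0.05 M), sealed tube, 50 °C; then air, MeCN, daylight, rt
Reagents that add atoms: none
Why: Thermal loss of one CO from 36 lets propyne coordinate and insert into the Cr=C bond with its CH terminus bonding to the carbene carbon, and CO insertion then gives the chromium-bound dienylketene O=C=C(CH3)–CH=C(OR)–C2=C3. Ring E closes by a thermal disrotatory six-electron electrocyclization of the ketene carbon onto C3, the alkene carbon beside Bh, and the cyclohexadienone tautomerizes to the phenol, held as its Cr(CO)3 complex 38 until air releases 39. The closest known reaction type is the Dötz benzannulation of cycloalkenyl alkoxycarbene chromium complexes with terminal alkynes. No stereocentre is formed, and the five present should not be touched under the neutral conditions. The step needs the normal alkyne regiochemistry (CH3 on the carbon next to the CO-derived C–OH), which the steric preference of terminal alkynes secures, while the orientation on the bicycle is fixed because the carbene sits on C2 beside Bq. Phenol formation instead of CO-free cyclopentannulation is favoured by the alkenyl (not aryl) carbene in THF, and the carbene oxygen ends as the 2-(trimethylsilyl)ethyl ether beside Bq with the free phenol beside Bh.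

Step 22
Reactants: 39 ring E phenol; 40 3-methylbutane-1,3-diol
Product: 41 ether alcohol
Conditions: 40 (3 equiv), PPh3, DIAD, THF, 0 °C → rt
Reagents that add atoms: none
Why: Mitsunobu etherification activates only the primary hydroxyl of the diol, which the hindered ring E phenol displaces under neutral conditions that leave the aryl silyl ethers and the tertiary alcohol alone.

Step 23
Reactants: 41 ether alcohol
Product: 42 tertiary acetate
Conditions: Ac2O, DMAP, Et3N, CH2Cl2, rt
Reagents that add atoms: acetic anhydride, CC(=O)OC(C)=O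
Why: DMAP-catalysed acylation acetylates the tertiary alcohol of the side chain, the only free hydroxyl left.

Step 24
Reactants: 42 tertiary acetate
Product: 43 aspergichromone B
Conditions: [(Me2N)3S][Me3SiF2] (10 equiv), DMF (degassed), 0 → 40 °C; aq. NH4Cl
Reagents that add atoms: none
Why: Fluoride removes the five silyl ethers and cleaves the 2-(trimethylsilyl)ethyl aryl ether by β-elimination (ethene and Me3SiF) in one operation, the anhydrous and weakly basic reagent sparing the tertiary acetate and the methyl ester.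

Compound list

1 | resorcinol (benzene-1,3-diol) | Oc1cccc(O)c1 | starting material
2 | 1,3-bis(methoxymethoxy)benzene | COCOc1cccc(OCOC)c1 | intermediate
3 | 2,3-dibromofuran | Brc1ccoc1Br | starting material
4 | aryllithium: [2,6-bis(methoxymethoxy)phenyl]lithium | [Li]c1c(OCOC)cccc1OCOC | intermediate
5 | arylzinc chloride: [2,6-bis(methoxymethoxy)phenyl]zinc chloride | Cl[Zn]c1c(OCOC)cccc1OCOC | intermediate
6 | 3-bromo-2-[2,6-bis(methoxymethoxy)phenyl]furan | COCOc1cccc(OCOC)c1-c1occc1Br | intermediate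
7 | 2-(3-bromofuran-2-yl)benzene-1,3-diol | Oc1cccc(O)c1-c1occc1Br | intermediate
8 | 3,5-dihydroxybenzyl alcohol | OCc1cc(O)cc(O)c1 | starting material
9 | [3,5-bis(methoxymethoxy)phenyl]methanol | OCc1cc(OCOC)cc(OCOC)c1 | intermediate
10 | {[3,5-bis(methoxymethoxy)phenyl]methoxy}tri(propan-2-yl)silane | COCOc1cc(CO[Si](C(C)C)(C(C)C)C(C)C)cc(OCOC)c1 | intermediate
11 | aryllithium: 10 lithiated between the two acetal oxygens | [Li]c1c(OCOC)cc(CO[Si](C(C)C)(C(C)C)C(C)C)cc1OCOC | intermediate
12 | 1-[2,6-bis(methoxymethoxy)-4-({[tri(propan-2-yl)silyl]oxy}methyl)phenyl]ethan-1-one | CC(=O)c1c(OCOC)cc(CO[Si](C(C)C)(C(C)C)C(C)C)cc1OCOC | intermediate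
13 | 1-[2,6-dihydroxy-4-({[tri(propan-2-yl)silyl]oxy}methyl)phenyl]ethan-1-one | CC(=O)c1c(O)cc(CO[Si](C(C)C)(C(C)C)C(C)C)cc1O | intermediate
14 | maleic anhydride | O=C1OC(=O)C=C1 | starting material
15 | exo anhydride cycloadduct (racemic): 2-bromo-1-(2,6-dihydroxyphenyl)-7-oxabicyclo[2.2.1]hept-2-ene-5,6-dicarboxylic anhydride, both carbonyls exo (syn to O7) | O=C3[C@H]2[C@@H](C(=O)O3)[C@H]1O[C@]2(c2c(O)cccc2O)C(=C1)Br | intermediate
16 | racemic lactone acid: as 15, but the exo C6 carbonyl is a six-membered aryl lactone with one ring F oxygen and C5 carries a free exo CO2H | O=C3[C@H]2[C@@H](C(=O)O)[C@H]1O[C@]2(c2c(O3)cccc2O)C(=C1)Br | intermediate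
17 | racemic lactol acid: 16 with the lactone C=O reduced to CH(OH) (both lactol epimers) | OC3[C@H]2[C@@H](C(=O)O)[C@H]1O[C@]2(c2c(O3)cccc2O)C(=C1)Br | intermediate
18 | tris(silyl) derivative (racemic): 17 with lactol OH, ring F OH and CO2H as tert-butyldimethylsilyl derivatives | CC(C)(C)[Si](C)(C)OC3[C@H]2[C@@H](C(=O)O[Si](C)(C)C(C)(C)C)[C@H]1O[C@]2(c2c(O3)cccc2O[Si](C)(C)C(C)(C)C)C(=C1)Br | intermediate
19 | racemic acyl chloride silyl acetal: exo C5–COCl; exo C6–CH(OSiMe2t-Bu)–O–ring F cyclic acetal; other ring F oxygen as OSiMe2t-Bu | CC(C)(C)[Si](C)(C)OC3[C@H]2[C@@H](C(Cl)=O)[C@H]1O[C@]2(c2c(O3)cccc2O[Si](C)(C)C(C)(C)C)C(=C1)Br | intermediate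
20 | trilithium enolate of 13 (enolate and both phenoxides) | C=C([O-])c1c([O-])cc(CO[Si](C(C)C)(C(C)C)C(C)C)cc1[O-].[Li+].[Li+].[Li+] | intermediate
21 | racemic β-diketone silyl acetal: C5–C(=O)–CH2–C(=O)–aryl (aryl = 2,6-dihydroxy-4-(i-Pr3SiOCH2)phenyl); C6 and ring F as in 19 | CC(C)(C)[Si](C)(C)OC3[C@H]2[C@@H](C(=O)CC(=O)c4c(O)cc(CO[Si](C(C)C)(C(C)C)C(C)C)cc4O)[C@H]1O[C@]2(c2c(O3)cccc2O[Si](C)(C)C(C)(C)C)C(=C1)Br | intermediate
22 | lactol diketone (racemic): 21 with the silyl acetal hydrolysed to the lactol | OC3[C@H]2[C@@H](C(=O)CC(=O)c4c(O)cc(CO[Si](C(C)C)(C(C)C)C(C)C)cc4O)[C@H]1O[C@]2(c2c(O3)cccc2O[Si](C)(C)C(C)(C)C)C(=C1)Br | intermediate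
23 | aroylcyclopentenone (racemic): ring C closed as a cyclopent-2-enone exo-fused at C5–C6 (ketone carbon on C5, enone CH on C6, aroyl group on the enone α-carbon); ring F carries one OH and one OSiMe2t-Bu | O=C1C(C(=O)c3c(O)cc(CO[Si](C(C)C)(C(C)C)C(C)C)cc3O)=C[C@H]2[C@@H]1[C@H]1O[C@]2(c2c(O)cccc2O[Si](C)(C)C(C)(C)C)C(=C1)Br | intermediate
24 | racemic chromanone: ring A phenol added to the enone CH of 23 (3-acylchroman-4-one, enolised; chromanone C2/C3 epimers) | O=C1C2C(Oc3cc(CO[Si](C(C)C)(C(C)C)C(C)C)cc(O)c3C2=O)[C@H]2[C@@H]1[C@H]1O[C@]2(c2c(O)cccc2O[Si](C)(C)C(C)(C)C)C(=C1)Br | intermediate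
25 | racemic chromone ketone diol: ring C ketone bonded to C5 and chromone C3, chromone C2 bonded to C6, exo,cis fusion; chromone 5-OH and 7-CH2OSi(i-Pr)3; ring F with one OH and one OSiMe2t-Bu; Br on C2 | O=C1c2c(oc3cc(CO[Si](C(C)C)(C(C)C)C(C)C)cc(O)c3c2=O)[C@H]2[C@@H]1[C@H]1O[C@]2(c2c(O)cccc2O[Si](C)(C)C(C)(C)C)C(=C1)Br | intermediate
26 | racemic tris(silyl) bromo ketone: 25 with both remaining phenols as tert-butyldimethylsilyl ethers | O=C1c2c(oc3cc(CO[Si](C(C)C)(C(C)C)C(C)C)cc(O[Si](C)(C)C(C)(C)C)c3c2=O)[C@H]2[C@@H]1[C@H]1O[C@]2(c2c(O[Si](C)(C)C(C)(C)C)cccc2O[Si](C)(C)C(C)(C)C)C(=C1)Br | intermediate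
27 | (1R,4R,5R,6R) bromo ketone: single enantiomer of 26 (oxanorbornene numbering) | O=C1c2c(oc3cc(CO[Si](C(C)C)(C(C)C)C(C)C)cc(O[Si](C)(C)C(C)(C)C)c3c2=O)[C@H]2[C@@H]1[C@H]1O[C@]2(c2c(O[Si](C)(C)C(C)(C)C)cccc2O[Si](C)(C)C(C)(C)C)C(=C1)Br | intermediate
28 | methoxyvinyl carbinol: 27 with 1-methoxyvinyl added to the ring C ketone; tertiary OH on the ring C face syn to O7, carbon substituent on the face of the C5/C6 hydrogens | C=C(OC)[C@@]1(O)c2c(oc3cc(CO[Si](C(C)C)(C(C)C)C(C)C)cc(O[Si](C)(C)C(C)(C)C)c3c2=O)[C@H]2[C@@H]1[C@H]1O[C@]2(c2c(O[Si](C)(C)C(C)(C)C)cccc2O[Si](C)(C)C(C)(C)C)C(=C1)Br | intermediate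
29 | hydroxy ester bromide: 28 with C(OMe)=CH2 converted into CO2Me | COC(=O)[C@@]1(O)c2c(oc3cc(CO[Si](C(C)C)(C(C)C)C(C)C)cc(O[Si](C)(C)C(C)(C)C)c3c2=O)[C@H]2[C@@H]1[C@H]1O[C@]2(c2c(O[Si](C)(C)C(C)(C)C)cccc2O[Si](C)(C)C(C)(C)C)C(=C1)Br | intermediate
30 | carboxylic acid: 29 with Br on C2 replaced by CO2H | COC(=O)[C@@]1(O)c2c(oc3cc(CO[Si](C(C)C)(C(C)C)C(C)C)cc(O[Si](C)(C)C(C)(C)C)c3c2=O)[C@H]2[C@@H]1[C@H]1O[C@]2(c2c(O[Si](C)(C)C(C)(C)C)cccc2O[Si](C)(C)C(C)(C)C)C(=C1)C(=O)O | intermediate
31 | bis(triethylsilyl) derivative: 30 as triethylsilyl ether (tertiary oxygen) and triethylsilyl ester | COC(=O)[C@@]1(O[Si](CC)(CC)CC)c2c(oc3cc(CO[Si](C(C)C)(C(C)C)C(C)C)cc(O[Si](C)(C)C(C)(C)C)c3c2=O)[C@H]2[C@@H]1[C@H]1O[C@]2(c2c(O[Si](C)(C)C(C)(C)C)cccc2O[Si](C)(C)C(C)(C)C)C(=C1)C(=O)O[Si](CC)(CC)CC | intermediate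
32 | acyl chloride: COCl on C2, tertiary OSiEt3 | COC(=O)[C@@]1(O[Si](CC)(CC)CC)c2c(oc3cc(CO[Si](C(C)C)(C(C)C)C(C)C)cc(O[Si](C)(C)C(C)(C)C)c3c2=O)[C@H]2[C@@H]1[C@H]1O[C@]2(c2c(O[Si](C)(C)C(C)(C)C)cccc2O[Si](C)(C)C(C)(C)C)C(=C1)C(Cl)=O | intermediate
33 | sodium acylchromate: Na[(OC)5Cr–C(=O)–C2] | COC(=O)[C@@]1(O[Si](CC)(CC)CC)c2c(oc3cc(CO[Si](C(C)C)(C(C)C)C(C)C)cc(O[Si](C)(C)C(C)(C)C)c3c2=O)[C@H]2[C@@H]1[C@H]1O[C@]2(c2c(O[Si](C)(C)C(C)(C)C)cccc2O[Si](C)(C)C(C)(C)C)C(=C1)C([O-])=[Cr].[Na+].[C-]#[O+].[C-]#[O+].[C-]#[O+].[C-]#[O+].[C-]#[O+] | intermediate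
34 | tetramethylammonium acylchromate: Me4N[(OC)5Cr–C(=O)–C2] | COC(=O)[C@@]1(O[Si](CC)(CC)CC)c2c(oc3cc(CO[Si](C(C)C)(C(C)C)C(C)C)cc(O[Si](C)(C)C(C)(C)C)c3c2=O)[C@H]2[C@@H]1[C@H]1O[C@]2(c2c(O[Si](C)(C)C(C)(C)C)cccc2O[Si](C)(C)C(C)(C)C)C(=C1)C([O-])=[Cr].C[N+](C)(C)C.[C-]#[O+].[C-]#[O+].[C-]#[O+].[C-]#[O+].[C-]#[O+] | intermediate
35 | acetoxycarbene complex: (OC)5Cr=C(OAc)–C2 | COC(=O)[C@@]1(O[Si](CC)(CC)CC)c2c(oc3cc(CO[Si](C(C)C)(C(C)C)C(C)C)cc(O[Si](C)(C)C(C)(C)C)c3c2=O)[C@H]2[C@@H]1[C@H]1O[C@]2(c2c(O[Si](C)(C)C(C)(C)C)cccc2O[Si](C)(C)C(C)(C)C)C(=C1)C(OC(C)=O)=[Cr].[C-]#[O+].[C-]#[O+].[C-]#[O+].[C-]#[O+].[C-]#[O+] | intermediate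
36 | carbene complex: pentacarbonylchromium [2-(trimethylsilyl)ethoxy]carbene on C2 of the fully substituted 7-oxanorbornene | COC(=O)[C@@]1(O[Si](CC)(CC)CC)c2c(oc3cc(CO[Si](C(C)C)(C(C)C)C(C)C)cc(O[Si](C)(C)C(C)(C)C)c3c2=O)[C@H]2[C@@H]1[C@H]1O[C@]2(c2c(O[Si](C)(C)C(C)(C)C)cccc2O[Si](C)(C)C(C)(C)C)C(=C1)C(OCC[Si](C)(C)C)=[Cr].[C-]#[O+].[C-]#[O+].[C-]#[O+].[C-]#[O+].[C-]#[O+] | intermediate
37 | propyne | CC#C | starting material
38 | tricarbonylchromium arene complex of 39 (Cr(CO)3 on ring E) | COC(=O)[C@@]1(O[Si](CC)(CC)CC)c2c(oc3cc(CO[Si](C(C)C)(C(C)C)C(C)C)cc(O[Si](C)(C)C(C)(C)C)c3c2=O)[C@H]2[C@@H]1[C@H]1O[C@]2(c2c(O[Si](C)(C)C(C)(C)C)cccc2O[Si](C)(C)C(C)(C)C)c2c(OCC[Si](C)(C)C)cc(C)c(O)c21.[Cr].[C-]#[O+].[C-]#[O+].[C-]#[O+] | intermediate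
39 | ring E phenol: ring E fused on C2–C3; from the Bq-side fusion carbon: C–OCH2CH2SiMe3, CH, C–CH3, C–OH, then the Bh-side fusion carbon | COC(=O)[C@@]1(O[Si](CC)(CC)CC)c2c(oc3cc(CO[Si](C(C)C)(C(C)C)C(C)C)cc(O[Si](C)(C)C(C)(C)C)c3c2=O)[C@H]2[C@@H]1[C@H]1O[C@]2(c2c(O[Si](C)(C)C(C)(C)C)cccc2O[Si](C)(C)C(C)(C)C)c2c(OCC[Si](C)(C)C)cc(C)c(O)c21 | intermediate
40 | 3-methylbutane-1,3-diol | CC(C)(O)CCO | starting material
41 | ether alcohol: phenol oxygen of 39 carrying the 3-hydroxy-3-methylbutyl group | COC(=O)[C@@]1(O[Si](CC)(CC)CC)c2c(oc3cc(CO[Si](C(C)C)(C(C)C)C(C)C)cc(O[Si](C)(C)C(C)(C)C)c3c2=O)[C@H]2[C@@H]1[C@H]1O[C@]2(c2c(O[Si](C)(C)C(C)(C)C)cccc2O[Si](C)(C)C(C)(C)C)c2c(OCC[Si](C)(C)C)cc(C)c(OCCC(C)(C)O)c21 | intermediate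
42 | tertiary acetate: 41 with the side-chain tertiary alcohol acetylated | COC(=O)[C@@]1(O[Si](CC)(CC)CC)c2c(oc3cc(CO[Si](C(C)C)(C(C)C)C(C)C)cc(O[Si](C)(C)C(C)(C)C)c3c2=O)[C@H]2[C@@H]1[C@H]1O[C@]2(c2c(O[Si](C)(C)C(C)(C)C)cccc2O[Si](C)(C)C(C)(C)C)c2c(OCC[Si](C)(C)C)cc(C)c(OCCC(C)(C)OC(C)=O)c21 | intermediate
43 | aspergichromone B | COC(=O)[C@@]1(O)c2c(oc3cc(CO)cc(O)c3c2=O)[C@H]2[C@@H]1[C@H]1O[C@]2(c2c(O)cccc2O)c2c(O)cc(C)c(OCCC(C)(C)OC(C)=O)c21 | target

Total step count: 24. Longest linear sequence: 20 steps (steps 1–3, then 8–24, from resorcinol); the ring A ketone 13 (steps 4–7) joins at step 11.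

Steps most likely to fail

1. Step 21 (benzannulation). The two ring F silyl ethers beside the carbene carbon may block alkyne uptake at chromium, so that CO loss ends in decomposition or in CO-free cyclopentannulation, or the ketene may be intercepted before it cyclises. Fallback (sets out from 29, rejoins at 43): the same dienylketene is generated without chromium by a Moore-type cyclobutenone ring expansion. Bromide 29 is silylated (Et3SiOTf, 2,6-lutidine) to the triethylsilyl ether F1. Bromine–lithium exchange (t-BuLi, THF–Et2O, −100 °C) gives the alkenyllithium F2, which adds to the free carbonyl of 4,4-dimethoxy-3-methylcyclobut-2-en-1-one; the alkoxide is silylated in the flask (Et3SiOTf) to the ketal F3. Oxalic acid on wet silica unmasks the cyclobutenone F4. Heating (toluene, 100 °C) opens the four-membered ring with outward rotation of the silyloxy group, and the dienylketene closes onto C3 to the phenol F5, the triethylsilyl analogue of 39. Mitsunobu etherification with 40 gives the ether alcohol F6, acetylation gives the acetate F7, and the fluoride treatment of step 24 then gives 43.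

2. Step 20 (carbene formation). The chromate dianion may transfer an electron to the chromone instead of attacking the acyl chloride, or the bulky dianion may fail to reach the acyl carbon beside Bq. Fallback (sets out from 29, rejoins at 34): the acylchromate is made in the classical way from an organolithium and Cr(CO)6. The alkenyllithium F2 (from 29 through the silyl ether F1, as above) is added to Cr(CO)6 (THF, −78 → 0 °C) to give the lithium acylchromate F8. Cation exchange with Me4NBr gives 34, which is carried through the acetyl bromide and alcohol part of step 20; steps 18 and 19 are bypassed.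

3. Step 18 (hydroxycarbonylation). Oxidative addition of zerovalent palladium into the C2–Br bond beside the quaternary bridgehead may be too slow, so that the bromide is recovered or aryl silyl ethers are lost on prolonged heating with aqueous amine. Fallback (sets out from 29, rejoins at 30): nickel-catalysed reductive carboxylation of the alkenyl bromide with CO2 (NiCl2(PPh3)2, Mn powder, Et4NI, CO2 1 atm, DMF, rt). It uses the smaller zerovalent nickel at room temperature, needs neither CO nor aqueous base, and gives 30 directly.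

Further compounds

F1 | step 21 | triethylsilyl ether of 29 | COC(=O)[C@@]1(O[Si](CC)(CC)CC)c2c(oc3cc(CO[Si](C(C)C)(C(C)C)C(C)C)cc(O[Si](C)(C)C(C)(C)C)c3c2=O)[C@H]2[C@@H]1[C@H]1O[C@]2(c2c(O[Si](C)(C)C(C)(C)C)cccc2O[Si](C)(C)C(C)(C)C)C(=C1)Br
F2 | step 21 | alkenyllithium (Li on C2) | COC(=O)[C@@]1(O[Si](CC)(CC)CC)c2c(oc3cc(CO[Si](C(C)C)(C(C)C)C(C)C)cc(O[Si](C)(C)C(C)(C)C)c3c2=O)[C@H]2[C@@H]1[C@H]1O[C@]2(c2c(O[Si](C)(C)C(C)(C)C)cccc2O[Si](C)(C)C(C)(C)C)C(=C1)[Li]
F3 | step 21 | ketal: 4,4-dimethoxy-3-methyl-1-(triethylsilyloxy)cyclobut-2-en-1-yl group on C2 | COC(=O)[C@@]1(O[Si](CC)(CC)CC)c2c(oc3cc(CO[Si](C(C)C)(C(C)C)C(C)C)cc(O[Si](C)(C)C(C)(C)C)c3c2=O)[C@H]2[C@@H]1[C@H]1O[C@]2(c2c(O[Si](C)(C)C(C)(C)C)cccc2O[Si](C)(C)C(C)(C)C)C(=C1)C3(O[Si](CC)(CC)CC)C=C(C)C3(OC)OC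
F4 | step 21 | cyclobutenone: 4-alkenyl-2-methyl-4-(triethylsilyloxy)cyclobut-2-en-1-one on C2 | COC(=O)[C@@]1(O[Si](CC)(CC)CC)c2c(oc3cc(CO[Si](C(C)C)(C(C)C)C(C)C)cc(O[Si](C)(C)C(C)(C)C)c3c2=O)[C@H]2[C@@H]1[C@H]1O[C@]2(c2c(O[Si](C)(C)C(C)(C)C)cccc2O[Si](C)(C)C(C)(C)C)C(=C1)C3(O[Si](CC)(CC)CC)C=C(C)C3=O
F5 | step 21 | phenol: 39 with OSiEt3 in place of the 2-(trimethylsilyl)ethoxy group | COC(=O)[C@@]1(O[Si](CC)(CC)CC)c2c(oc3cc(CO[Si](C(C)C)(C(C)C)C(C)C)cc(O[Si](C)(C)C(C)(C)C)c3c2=O)[C@H]2[C@@H]1[C@H]1O[C@]2(c2c(O[Si](C)(C)C(C)(C)C)cccc2O[Si](C)(C)C(C)(C)C)c2c(O[Si](CC)(CC)CC)cc(C)c(O)c21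
F6 | step 21 | ether alcohol: 41 with OSiEt3 in place of the 2-(trimethylsilyl)ethoxy group | COC(=O)[C@@]1(O[Si](CC)(CC)CC)c2c(oc3cc(CO[Si](C(C)C)(C(C)C)C(C)C)cc(O[Si](C)(C)C(C)(C)C)c3c2=O)[C@H]2[C@@H]1[C@H]1O[C@]2(c2c(O[Si](C)(C)C(C)(C)C)cccc2O[Si](C)(C)C(C)(C)C)c2c(O[Si](CC)(CC)CC)cc(C)c(OCCC(C)(C)O)c21
F7 | step 21 | acetate: 42 with OSiEt3 in place of the 2-(trimethylsilyl)ethoxy group | COC(=O)[C@@]1(O[Si](CC)(CC)CC)c2c(oc3cc(CO[Si](C(C)C)(C(C)C)C(C)C)cc(O[Si](C)(C)C(C)(C)C)c3c2=O)[C@H]2[C@@H]1[C@H]1O[C@]2(c2c(O[Si](C)(C)C(C)(C)C)cccc2O[Si](C)(C)C(C)(C)C)c2c(O[Si](CC)(CC)CC)cc(C)c(OCCC(C)(C)OC(C)=O)c21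
F8 | step 20 | lithium acylchromate: Li[(OC)5Cr–C(=O)–C2] | COC(=O)[C@@]1(O[Si](CC)(CC)CC)c2c(oc3cc(CO[Si](C(C)C)(C(C)C)C(C)C)cc(O[Si](C)(C)C(C)(C)C)c3c2=O)[C@H]2[C@@H]1[C@H]1O[C@]2(c2c(O[Si](C)(C)C(C)(C)C)cccc2O[Si](C)(C)C(C)(C)C)C(=C1)C([O-])=[Cr].[Li+].[C-]#[O+].[C-]#[O+].[C-]#[O+].[C-]#[O+].[C-]#[O+]
F0 | step 18 | none | none
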